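**Retrosynthetic overview**
- The plan rests on ring B of the chromene half (C4a, C5, C6, C7, C8, C8a). Its carbons alternate oxygen-bearing (C5, C7, C8a) with carbon- or hydrogen-bearing (C4a, C6, C8), and it shares C4a–C8a with pyran ring C (O1, C2, C3, C4, C4a, C8a). This is the imprint of three oxygenated alkynes joined head to tail.
- Last bond: bridge CH2 to ring A, made from the ortho-quinone methide of a 6-(methoxymethyl)chromene-5,7-diol and isobutyrylfilicinic acid (ring A, dearomatised from phloroglucinol in a side branch).
- Key disconnection: C4a–C8a, C5–C6 and C7–C8 in one rhodium-catalysed [2+2+2] cycloaddition. A 1,7-diyne (siloxyalkyne at one end, tertiary ethynyl ether at the other) reacts with a siloxyalkyne that brings C6, C7 and the bridge carbon, so rings B and C form together from acyclic material.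
- C3=C4 is carried through this step as C3H2–C4H(OMe), because an allyl ethynyl ether would rearrange by a [3,3] shift to a ketene far below room temperature. Methanol is eliminated only after C8 has been brominated and acylated, which also keeps NBS away from an alkene.
- In the diyne the siloxyalkyne is made before the ethynyl ether, so that only one terminal alkyne is ever present. Ring order: A (side branch), then B and C together, then the bridge.

Key step: step 8

Assumption: the target is achiral. Compounds 4 to 21 carry one stereocentre (the later C4), are used as racemates, and lose it in step 11.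

**Step 1**
Reactants: 1 3-methylbutane-1,3-diol
Product: 2 3-hydroxy-3-methylbutanal
Conditions: 2,2,6,6-tetramethylpiperidin-1-oxyl (TEMPO, 10 mol%), PhI(OAc)2 (1.1 equiv), CH2Cl2, rt
Reagents that add atoms: none
Why: TEMPO-catalysed oxoammonium oxidation takes the primary alcohol to the aldehyde and cannot touch the tertiary alcohol.

**Step 2**
Reactants: 2 3-hydroxy-3-methylbutanal; 3 ethynylmagnesium bromide
Product: 4 5-methylhex-1-yne-3,5-diol (racemic)
Conditions: 3 (2.5 equiv), THF, −20 °C to rt, 2 added to 3
Reagents that add atoms: none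
Why: 1,2-Addition of an alkynyl Grignard reagent to the aldehyde follows deprotonation of the hydroxyl group by the first equivalent, and the new carbinol centre (later C4) forms as a racemate, which is acceptable because step 11 erases it.

**Step 3**
Reactants: 4 5-methylhex-1-yne-3,5-diol
Product: 5 4-methoxy-2-methylhex-5-yn-2-ol (racemic)
Conditions: NaH (1.05 equiv), MeI (1.2 equiv), THF, 0 °C
Reagents that add atoms: iodomethane, CI
Why: Williamson etherification in which one equivalent of base places the alkoxide on the more acidic and less hindered propargylic oxygen, so the tertiary hydroxyl stays free; a methyl ether cannot migrate under the KH of step 5.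

**Step 4**
Reactants: 5 4-methoxy-2-methylhex-5-yn-2-ol
Product: 7 4-methoxy-2-methyl-6-(triisopropylsilyloxy)hex-5-yn-2-ol (racemic), via dilithium ynolate alkoxide 6 (not isolated)
Conditions: n-BuLi (2.05 equiv), THF, −78 °C; t-BuOOLi (from t-BuOOH and LiN(SiMe3)2, 1.1 equiv), −78 to 0 °C; TIPSOTf (1.1 equiv), −78 °C
Reagents that add atoms: tert-butyl hydroperoxide, CC(C)(C)OO; triisopropylsilyl triflate, CC(C)[Si](OS(=O)(=O)C(F)(F)F)(C(C)C)C(C)C
Why: Oxidation of the lithium acetylide with lithium tert-butyl peroxide gives the ynolate, which the bulky silyl triflate captures on oxygen (the known route from terminal alkynes to 1-siloxyalkynes), while the tertiary lithium alkoxide, like the t-BuOLi released by the oxidation, is too hindered to be silylated at −78 °C.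

**Step 5**
Reactants: 7 4-methoxy-2-methyl-6-(triisopropylsilyloxy)hex-5-yn-2-ol; 8 trichloroethylene
Product: 10 5-[(E)-1,2-dichloroethenyloxy]-3-methoxy-5-methyl-1-(triisopropylsilyloxy)hex-1-yne (racemic), via dichloroacetylene 9 (not isolated)
Conditions: KH (1.2 equiv), THF, 0 °C; 8 (1.1 equiv), −50 °C to rt
Reagents that add atoms: none
Why: This is the first half of the trichloroethylene route to alkynyl ethers, in which the potassium alkoxide adds anti to dichloroacetylene formed in situ (hence E), and the siloxyalkyne is inert because it has no acidic hydrogen and its silicon is shielded from the hindered alkoxide.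

**Step 6**
Reactants: 10 5-[(E)-1,2-dichloroethenyloxy]-3-methoxy-5-methyl-1-(triisopropylsilyloxy)hex-1-yne
Product: 13 5-(ethynyloxy)-3-methoxy-5-methyl-1-(triisopropylsilyloxy)hex-1-yne (racemic), via chloroethynyl ether 11 (not isolated), via lithium alkoxyacetylide 12 (not isolated)
Conditions: n-BuLi (2.05 equiv), THF, −78 °C; then H2O in THF, −78 °C; work-up and Et3N-deactivated silica below 10 °C, stored at −20 °C
Reagents that add atoms: none
Why: β-Elimination of HCl followed by chlorine–lithium exchange (second half of the trichloroethylene route) is fast at −78 °C, so with the isolated ether 10 and an exact charge of base no n-BuLi should remain to attack the shielded triisopropylsilyl group.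

**Step 7**
Reactants: 14 methyl propargyl ether
Product: 16 3-methoxy-1-(triisopropylsilyloxy)prop-1-yne, via lithium ynolate 15 (not isolated)
Conditions: n-BuLi (1.0 equiv), THF, −78 °C; t-BuOOLi (from t-BuOOH and LiN(SiMe3)2, 1.1 equiv), −78 to 0 °C; TIPSOTf (1.1 equiv), −78 °C
Reagents that add atoms: tert-butyl hydroperoxide, CC(C)(C)OO; triisopropylsilyl triflate, CC(C)[Si](OS(=O)(=O)C(F)(F)F)(C(C)C)C(C)C
Why: The same acetylide oxidation and O-silylation of the ynolate as in step 4, applied to a simple terminal alkyne.

**Step 8**
Reactants: 13 5-(ethynyloxy)-3-methoxy-5-methyl-1-(triisopropylsilyloxy)hex-1-yne; 16 3-methoxy-1-(triisopropylsilyloxy)prop-1-yne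
Product: 17 4-methoxy-6-(methoxymethyl)-2,2-dimethyl-5,7-bis(triisopropylsilyloxy)chromane (racemic)
Conditions: [Rh(cod)2]BF4 (10 mol%), rac-BINAP (10 mol%), pre-activated with H2 (1 atm) in CH2Cl2; 16 (2 equiv), 2,6-di-tert-butylpyridine (20 mol%), CH2Cl2, 20 °C, 13 added over 3 h by syringe pump
Reagents that add atoms: none
Why: Proposed new method: the cationic monovalent rhodium–BINAP fragment binds both alkynes of 13 and couples them oxidatively (C4a–C8a) to a trivalent rhodacyclopentadiene, which closes the six-membered pyran ring C, after which 16 inserts (C7–C8) and reductive elimination (C5–C6) closes benzene ring B, so that all six carbons of ring B come from three alkynes. The closest known reaction type is the rhodium-catalysed [2+2+2] cycloaddition of ether-linked and alkynyl-ether-linked 1,6- and 1,7-diynes with monoalkynes at room temperature; new here is that all three alkynes are oxygen-substituted and that a siloxyalkyne is the inserting partner. Cross- over homo-trimerisation is served by the tether, the gem-dimethyl group at C2, the slow addition of 13 and an excess of the hindered 16, which should not trimerise on its own. The insertion must join the silyloxy-bearing carbon of 16 to C8 and its CH2OMe-bearing carbon to C5; this is favoured electronically, because every new bond then links an electrophilic oxygen-bearing alkyne carbon to a nucleophilic β-carbon, and sterically, because the bulky silyloxy end goes next to the only unsubstituted terminus (C8–H) and away from the silyloxy group on C5. No stereocentre is formed, and C4 is a racemic spectator. Room temperature and a proton scavenger are needed because the tertiary ethynyl ether fragments by a retro-ene reaction on warming and both siloxyalkynes are acid-labile.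

**Step 9**
Reactants: 17 4-methoxy-6-(methoxymethyl)-2,2-dimethyl-5,7-bis(triisopropylsilyloxy)chromane
Product: 18 8-bromo-4-methoxy-6-(methoxymethyl)-2,2-dimethyl-5,7-bis(triisopropylsilyloxy)chromane (racemic)
Conditions: NBS (1.0 equiv), NaHCO3 (solid), CH2Cl2, −40 to 0 °C, dark
Reagents that add atoms: N-bromosuccinimide, O=C1CCC(=O)N1Br
Why: Electrophilic aromatic bromination at C8, the only free ring position and one activated by O1 and the C7 oxygen (ortho) and the C5 oxygen (para), with no alkene yet present to compete for NBS.

**Step 10**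
Reactants: 18 8-bromo-4-methoxy-6-(methoxymethyl)-2,2-dimethyl-5,7-bis(triisopropylsilyloxy)chromane; 19 isobutyric anhydride
Product: 21 1-[4-methoxy-6-(methoxymethyl)-2,2-dimethyl-5,7-bis(triisopropylsilyloxy)chroman-8-yl]-2-methylpropan-1-one (racemic), via C8 aryllithium 20 (not isolated)
Conditions: n-BuLi (1.05 equiv), THF, −78 °C, 10 min; cannulated into 19 (3 equiv), THF, −78 °C
Reagents that add atoms: none
Why: Bromine–lithium exchange followed by acylation of the aryllithium with an anhydride; at −78 °C the retro-Brook shift of the bulky silyl group is slow, and the doubly ortho-substituted ketone resists a second addition.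

**Step 11**
Reactants: 21 1-[4-methoxy-6-(methoxymethyl)-2,2-dimethyl-5,7-bis(triisopropylsilyloxy)chroman-8-yl]-2-methylpropan-1-one
Product: 22 1-[6-(methoxymethyl)-2,2-dimethyl-5,7-bis(triisopropylsilyloxy)-2H-chromen-8-yl]-2-methylpropan-1-one
Conditions: camphorsulfonic acid (5 mol%), toluene, 70 °C, 4 Å MS (Soxhlet)
Reagents that add atoms: none
Why: Acid-catalysed E1 loss of methanol from a 4-alkoxychromane; the secondary C4 cation (stabilised by O1 and the C5 and C7 oxygens, with relief of peri strain) should form far faster than the primary cation at the C6 side chain, which has no β-hydrogen and can only recombine with methanol.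

**Step 12**
Reactants: 22 1-[6-(methoxymethyl)-2,2-dimethyl-5,7-bis(triisopropylsilyloxy)-2H-chromen-8-yl]-2-methylpropan-1-one
Product: 23 1-[5,7-dihydroxy-6-(methoxymethyl)-2,2-dimethyl-2H-chromen-8-yl]-2-methylpropan-1-one
Conditions: Bu4NF (2.2 equiv), AcOH (2.2 equiv), THF, 0 °C
Reagents that add atoms: none
Why: Fluoride cleavage of aryl silyl ethers, buffered with acetic acid so that little free phenoxide is present and methoxide is not expelled from the side chain too early.

**Step 13**
Reactants: 24 phloroglucinol; 25 isobutyryl chloride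
Product: 26 2-methyl-1-(2,4,6-trihydroxyphenyl)propan-1-one
Conditions: AlCl3 (3 equiv), PhNO2/CH2Cl2, 0 to 40 °C
Reagents that add atoms: none
Why: Friedel–Crafts acylation that stops after one acyl group because the chelated ketone deactivates the ring.

**Step 14**
Reactants: 26 2-methyl-1-(2,4,6-trihydroxyphenyl)propan-1-one
Product: 27 isobutyrylfilicinic acid, 3,5-dihydroxy-6,6-dimethyl-2-(2-methylpropanoyl)cyclohexa-2,4-dien-1-one
Conditions: NaOMe (3 equiv), MeI (2.2 equiv), MeOH, 0 °C to rt
Reagents that add atoms: iodomethane, CI
Why: Base-mediated dearomative C-methylation of an acylphloroglucinol, the known route to acylfilicinic acids, in which both methyl groups enter at the same ring carbon and the limited charge of MeI holds back tri- and tetramethylation.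

**Step 15**
Reactants: 23 1-[5,7-dihydroxy-6-(methoxymethyl)-2,2-dimethyl-2H-chromen-8-yl]-2-methylpropan-1-one; 27 isobutyrylfilicinic acid
Product: 29 uliginosin B, via ortho-quinone methide 28 (not isolated)
Conditions: 27 (1.2 equiv), toluene, 90 °C, 4 Å MS
Reagents that add atoms: none
Why: The acidic enol 27 helps 23 to lose methanol to the ortho-quinone methide 28, whose exocyclic CH2 is attacked by the only unsubstituted ring carbon of 27 in a Michael-type addition driven by rearomatisation of ring B, a known way to methylene-bridged acylphloroglucinols.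

**Compound list**
1 | 3-methylbutane-1,3-diol | CC(C)(O)CCO | starting material
2 | 3-hydroxy-3-methylbutanal | CC(C)(O)CC=O | intermediate
3 | ethynylmagnesium bromide | C#C[Mg]Br | starting material
4 | 5-methylhex-1-yne-3,5-diol (racemic) | CC(C)(O)CC(O)C#C | intermediate
5 | 4-methoxy-2-methylhex-5-yn-2-ol (racemic) | CC(C)(O)CC(OC)C#C | intermediate
6 | dilithium ynolate alkoxide derived from 5 | [Li+].[Li+].CC(C)([O-])CC(OC)C#C[O-] | intermediate (not isolated)
7 | 4-methoxy-2-methyl-6-(triisopropylsilyloxy)hex-5-yn-2-ol (racemic) | CC(C)(O)CC(OC)C#CO[Si](C(C)C)(C(C)C)C(C)C | intermediate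
8 | trichloroethylene | ClC=C(Cl)Cl | starting material
9 | dichloroacetylene | ClC#CCl | intermediate (not isolated)
10 | 5-[(E)-1,2-dichloroethenyloxy]-3-methoxy-5-methyl-1-(triisopropylsilyloxy)hex-1-yne (racemic) | CC(C)(CC(OC)C#CO[Si](C(C)C)(C(C)C)C(C)C)O/C(Cl)=C\Cl | intermediate
11 | 5-(chloroethynyloxy)-3-methoxy-5-methyl-1-(triisopropylsilyloxy)hex-1-yne | ClC#COC(C)(C)CC(OC)C#CO[Si](C(C)C)(C(C)C)C(C)C | intermediate (not isolated)
12 | lithium alkoxyacetylide of 13 | [Li]C#COC(C)(C)CC(OC)C#CO[Si](C(C)C)(C(C)C)C(C)C | intermediate (not isolated)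
13 | 5-(ethynyloxy)-3-methoxy-5-methyl-1-(triisopropylsilyloxy)hex-1-yne (racemic) | C#COC(C)(C)CC(OC)C#CO[Si](C(C)C)(C(C)C)C(C)C | intermediate
14 | methyl propargyl ether | COCC#C | starting material
15 | lithium 3-methoxyprop-1-yn-1-olate | [Li+].COCC#C[O-] | intermediate (not isolated)
16 | 3-methoxy-1-(triisopropylsilyloxy)prop-1-yne | COCC#CO[Si](C(C)C)(C(C)C)C(C)C | intermediate
17 | 4-methoxy-6-(methoxymethyl)-2,2-dimethyl-5,7-bis(triisopropylsilyloxy)chromane (racemic) | CC1(C)CC(OC)c2c(O[Si](C(C)C)(C(C)C)C(C)C)c(COC)c(O[Si](C(C)C)(C(C)C)C(C)C)cc2O1 | intermediate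
18 | 8-bromo-4-methoxy-6-(methoxymethyl)-2,2-dimethyl-5,7-bis(triisopropylsilyloxy)chromane (racemic) | CC1(C)CC(OC)c2c(O[Si](C(C)C)(C(C)C)C(C)C)c(COC)c(O[Si](C(C)C)(C(C)C)C(C)C)c(Br)c2O1 | intermediate
19 | isobutyric anhydride | CC(C)C(=O)OC(=O)C(C)C | starting material
20 | C8 aryllithium derived from 18 | [Li]c1c(O[Si](C(C)C)(C(C)C)C(C)C)c(COC)c(O[Si](C(C)C)(C(C)C)C(C)C)c2c1OC(C)(C)CC2OC | intermediate (not isolated)
21 | 1-[4-methoxy-6-(methoxymethyl)-2,2-dimethyl-5,7-bis(triisopropylsilyloxy)chroman-8-yl]-2-methylpropan-1-one (racemic) | CC1(C)CC(OC)c2c(O[Si](C(C)C)(C(C)C)C(C)C)c(COC)c(O[Si](C(C)C)(C(C)C)C(C)C)c(C(=O)C(C)C)c2O1 | intermediate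
22 | 1-[6-(methoxymethyl)-2,2-dimethyl-5,7-bis(triisopropylsilyloxy)-2H-chromen-8-yl]-2-methylpropan-1-one | CC1(C)C=Cc2c(O[Si](C(C)C)(C(C)C)C(C)C)c(COC)c(O[Si](C(C)C)(C(C)C)C(C)C)c(C(=O)C(C)C)c2O1 | intermediate
23 | 1-[5,7-dihydroxy-6-(methoxymethyl)-2,2-dimethyl-2H-chromen-8-yl]-2-methylpropan-1-one | CC1(C)C=Cc2c(O)c(COC)c(O)c(C(=O)C(C)C)c2O1 | intermediate
24 | phloroglucinol | Oc1cc(O)cc(O)c1 | starting material
25 | isobutyryl chloride | CC(C)C(=O)Cl | starting material
26 | 2-methyl-1-(2,4,6-trihydroxyphenyl)propan-1-one | CC(C)C(=O)c1c(O)cc(O)cc1O | intermediate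
27 | isobutyrylfilicinic acid | CC(C)C(=O)C1=C(O)C=C(O)C(C)(C)C1=O | intermediate
28 | 7-hydroxy-2,2-dimethyl-6-methylidene-8-(2-methylpropanoyl)-2H-chromen-5(6H)-one (ortho-quinone methide) | C=C1C(=O)C2=C(OC(C)(C)C=C2)C(C(=O)C(C)C)=C1O | intermediate (not isolated)
29 | uliginosin B | CC(C)C(=O)C1=C(O)C(Cc2c(O)c3c(c(C(=O)C(C)C)c2O)OC(C)(C)C=C3)=C(O)C(C)(C)C1=O | target

**Step count**
Total: 15 steps. Longest linear sequence: 12 steps (steps 1–6, 8–12, 15).

**Steps most likely to fail**

Step 8.
- Risks: retro-ene fragmentation of the tertiary ethynyl ether, metal- or acid-induced ionisation of the propargylic methyl ethers, and oligomerisation of the diyne. The hindered siloxyalkyne may also fail to insert, or insert with reversed orientation.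
- Fallback (known chemistry): it sets out from 26 and comes back at 28, and so at 29. It builds ring C on a preformed ring B.
- Condensation of 26 with 3-methylbut-2-enal under ethylenediammonium diacetate catalysis (Knoevenagel condensation, then oxa-6π electrocyclisation) should give, after separation from the 6-acyl regioisomer, 1-(5,7-dihydroxy-2,2-dimethyl-2H-chromen-8-yl)-2-methylpropan-1-one F1.
- Mannich aminomethylation of the free C6 with dimethylmethyleneiminium iodide gives 1-{6-[(dimethylamino)methyl]-5,7-dihydroxy-2,2-dimethyl-2H-chromen-8-yl}-2-methylpropan-1-one F2.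
- Heating F2 with 27 expels dimethylamine to give 28, which 27 traps to 29.

Step 6.
- Risks: attack of n-BuLi at silicon with loss of the silyl group as the ynolate, and fragmentation of the product during work-up.
- Fallback: it sets out from 7 and comes back at 12, and so at 13.
- The potassium alkoxide of 7 (KH, THF) is added to chloroacetylene generated in situ from cis-1,2-dichloroethene. Anti addition gives 5-[(Z)-2-chloroethenyloxy]-3-methoxy-5-methyl-1-(triisopropylsilyloxy)hex-1-yne F3.
- F3 needs only an anti β-elimination and no halogen–metal exchange. The hindered, non-nucleophilic amide LiN(i-Pr)2 (2 equiv, THF, −78 to −30 °C) therefore suffices to reach 12, which is protonated to 13.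

Step 11.
- Risks: competing ionisation of the C6 methoxymethyl group and cationic oligomerisation of the newly formed chromene.
- Fallback: it sets out from 21 and comes back at 23. It replaces the acid-driven E1 path by a phenoxide-driven one.
- Desilylation of 21 (Bu4NF, AcOH, THF) gives 1-[5,7-dihydroxy-4-methoxy-6-(methoxymethyl)-2,2-dimethylchroman-8-yl]-2-methylpropan-1-one F4.
- Warming F4 with K2CO3 in MeOH (60 °C) lets the phenoxide expel the C4 methoxide to a quinone methide, which tautomerises irreversibly (loss of a C3 proton) to the chromene 23.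
- Any quinone methide formed at the C6 side chain only takes methanol up again.

**Further compounds**
F1 | step 8 | 1-(5,7-dihydroxy-2,2-dimethyl-2H-chromen-8-yl)-2-methylpropan-1-one | CC1(C)C=Cc2c(O)cc(O)c(C(=O)C(C)C)c2O1
F2 | step 8 | 1-{6-[(dimethylamino)methyl]-5,7-dihydroxy-2,2-dimethyl-2H-chromen-8-yl}-2-methylpropan-1-one | CC1(C)C=Cc2c(O)c(CN(C)C)c(O)c(C(=O)C(C)C)c2O1
F3 | step 6 | 5-[(Z)-2-chloroethenyloxy]-3-methoxy-5-methyl-1-(triisopropylsilyloxy)hex-1-yne (racemic) | CC(C)(CC(OC)C#CO[Si](C(C)C)(C(C)C)C(C)C)O/C=C\Cl
F4 | step 11 | 1-[5,7-dihydroxy-4-methoxy-6-(methoxymethyl)-2,2-dimethylchroman-8-yl]-2-methylpropan-1-one (racemic) | CC1(C)CC(OC)c2c(O)c(COC)c(O)c(C(=O)C(C)C)c2O1
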